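**Assumption:** the carbinol centre in the given SMILES is R, and for the new step 1 the catalyst antipode that gives Re-face addition is used; its sense of induction cannot be predicted and is confirmed on the first run against material from the known-chemistry fallback.

## Retrosynthetic overview

1. Target ⇒ bis(indolyl)-2,5-dichloroquinone: both C–OMe bonds are made last, by double methoxide-for-chloride exchange.
2. Dichloroquinone ⇒ 2,5-dichloro-1,4-benzoquinone + two indoles: two successive acid-promoted C3 conjugate additions, each followed by DDQ re-oxidation (hindered left indole first, chiral right indole second).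
3. Right indole ⇒ (R)-3-methyl-1-(2-nitrophenyl)but-3-en-2-ol: pyrrole ring by Bartoli annulation, the ortho side chain becoming the C7 substituent.
4. That nitro alcohol ⇒ 2-nitrotoluene + methacrolein: the only stereocentre is set by a new chiral-iminophosphorane-catalysed benzylic 1,2-addition (vinylogous Henry reaction).
5. Left indole ⇒ o-toluidine + methyl 2,2-dimethylbut-3-enoate by Smith–Madelung annulation. Ring order: right pyrrole ring, then left pyrrole ring; both benzo rings and the quinone ring are bought.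

## Route

**Step 1**
Reactants: 1 2-nitrotoluene; 2 methacrolein (2-methylprop-2-enal)
Product: 3 (2R)-3-methyl-1-(2-nitrophenyl)but-3-en-2-ol
Conditions: 1 (5 equiv), 2 (1 equiv, added over 6 h), enantiopure P-spiro tetraaminophosphonium chloride (two valine-derived 4-isopropyl-5,5-di(p-tolyl)-1,3,2-diazaphospholidine rings spiro-fused at P, four N–H; 5 mol%), KOt-Bu (5 mol%), THF, −40 °C, 24 h; TFA (10 mol%) quench at −40 °C
Reagents that add atoms: none
Why: Proposed new method: the triaminoiminophosphorane formed from the salt and KOt-Bu should deprotonate the ortho-methyl group (pKa near 20 in DMSO) reversibly, and the resulting o-nitrobenzyl anion is a vinylogous nitronate held on the chiral aminophosphonium cation by two N–H···O hydrogen bonds, so its benzylic carbon adds 1,2 to the aldehyde on the Re face inside the chiral ion pair to give the R carbinol, with proton transfer to the alkoxide turning the catalyst over; low temperature, excess 1 and slow addition of 2 are meant to suppress conjugate addition, retro-addition and enal polymerisation; the closest known reaction types are the racemic base-mediated hydroxyalkylation of o-nitrotoluenes with aldehydes and the chiral iminophosphorane-catalysed enantioselective Henry (nitroaldol) reaction of nitroalkanes.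

**Step 2**
Reactants: 3 (2R)-3-methyl-1-(2-nitrophenyl)but-3-en-2-ol; 4 vinylmagnesium bromide
Product: 6 (2R)-1-(1H-indol-7-yl)-3-methylbut-3-en-2-ol, via nitrosoarene 5 (not isolated)
Conditions: 4 (4.5 equiv, 1 M in THF), THF, −45 °C, 1 h; sat. aq. NH4Cl
Reagents that add atoms: none
Why: Bartoli indole synthesis: one equivalent of 4 deprotonates the alcohol, the next reduces the nitro group to nitrosoarene 5, a further one adds at the nitroso oxygen, and [3,3]-sigmatropic shift onto the free ortho carbon (helped by the bulky ortho substituent), ring closure and loss of water give the 7-substituted indole, while the carbinol centre rides through as a spectator magnesium alkoxide.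

**Step 3**
Reactants: 7 o-toluidine (2-methylaniline); 8 methyl 2,2-dimethylbut-3-enoate
Product: 10 2-(2-methylbut-3-en-2-yl)-1H-indole, via N-(trimethylsilyl)-2-methylaniline 9 (not isolated)
Conditions: n-BuLi (1.0 equiv), hexane, 0 °C; TMSCl (1.0 equiv), rt; n-BuLi (2.2 equiv), hexane, reflux, 6 h; 8 (1.0 equiv), THF, −78 °C → rt; aq. NH4Cl
Reagents that add atoms: none
Why: Smith-modified Madelung indole synthesis: N-silylation allows clean N,C-dilithiation, the benzylic carbanion acylates with the non-enolisable ester 8, and intramolecular aza-Peterson olefination of the resulting ketone by the N-silyl anilide closes the pyrrole ring (no stereocentre).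

**Step 4**
Reactants: 10 2-(2-methylbut-3-en-2-yl)-1H-indole; 11 2,5-dichloro-1,4-benzoquinone
Product: 13 2,5-dichloro-3-[2-(2-methylbut-3-en-2-yl)-1H-indol-3-yl]-1,4-benzoquinone, via hydroquinone adduct 12 (not isolated)
Conditions: 11 (1.2 equiv), AcOH, rt, 12 h; then DDQ (1.1 equiv), THF, rt, 1 h
Reagents that add atoms: none
Why: Acid-promoted Friedel–Crafts-type conjugate (Michael) addition of indole C3 to a C–H carbon of the chloroquinone gives hydroquinone 12, which DDQ dehydrogenates to the quinone; acetic acid is mild enough for the acid-sensitive tert-allyl group.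

**Step 5**
Reactants: 13 2,5-dichloro-3-[2-(2-methylbut-3-en-2-yl)-1H-indol-3-yl]-1,4-benzoquinone; 6 (2R)-1-(1H-indol-7-yl)-3-methylbut-3-en-2-ol
Product: 15 2,5-dichloro-3-{7-[(2R)-2-hydroxy-3-methylbut-3-en-1-yl]-1H-indol-3-yl}-6-[2-(2-methylbut-3-en-2-yl)-1H-indol-3-yl]-1,4-benzoquinone, via bis(indolyl)hydroquinone 14 (not isolated)
Conditions: 6 (1.1 equiv), AcOH, 40 °C, 24 h; then DDQ (1.1 equiv), THF, rt, 1 h
Reagents that add atoms: none
Why: Second acid-promoted indole conjugate addition and DDQ re-oxidation: 13 has a single free C–H carbon, para to the first indole, so only the 2,5-diaryl pattern can form, and the secondary allylic alcohol is not ionised in acetic acid, so the stereocentre is kept.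

**Step 6**
Reactants: 15 2,5-dichloro-3-{7-[(2R)-2-hydroxy-3-methylbut-3-en-1-yl]-1H-indol-3-yl}-6-[2-(2-methylbut-3-en-2-yl)-1H-indol-3-yl]-1,4-benzoquinone
Product: 18 Asterriquinone I, via monomethoxy chloroquinone 16 (not isolated), via isomeric monomethoxy chloroquinone 17 (not isolated)
Conditions: NaOMe (6 equiv), anhydrous MeOH/THF 3:1, 0 °C → rt, 2 h; AcOH quench
Reagents that add atoms: sodium methoxide, [Na+].[O-]C
Why: Double addition–elimination (vinylogous acyl substitution) of methoxide at the two chlorine-bearing carbons, each β to a quinone carbonyl; anhydrous conditions stop the reaction at the dimethyl ether, and the carbinol centre is not involved.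

## Compound list

1 | 2-nitrotoluene (1-methyl-2-nitrobenzene) | Cc1ccccc1[N+](=O)[O-] | starting material
2 | methacrolein (2-methylprop-2-enal) | CC(=C)C=O | starting material
3 | (2R)-3-methyl-1-(2-nitrophenyl)but-3-en-2-ol | O=[N+]([O-])c1ccccc1C[C@@H](O)C(C)=C | intermediate
4 | vinylmagnesium bromide | C=C[Mg]Br | starting material
5 | (2R)-3-methyl-1-(2-nitrosophenyl)but-3-en-2-ol (nitrosoarene, present as its bromomagnesium alkoxide, not isolated) | O=Nc1ccccc1C[C@@H](O)C(C)=C | intermediate
6 | (2R)-1-(1H-indol-7-yl)-3-methylbut-3-en-2-ol | c1cc2cccc(C[C@@H](O)C(C)=C)c2[nH]1 | intermediate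
7 | o-toluidine (2-methylaniline) | Cc1ccccc1N | starting material
8 | methyl 2,2-dimethylbut-3-enoate | C=CC(C)(C)C(=O)OC | starting material
9 | N-(trimethylsilyl)-2-methylaniline (not isolated) | Cc1ccccc1N[Si](C)(C)C | intermediate
10 | 2-(2-methylbut-3-en-2-yl)-1H-indole | C=CC(C)(C)c1cc2ccccc2[nH]1 | intermediate
11 | 2,5-dichloro-1,4-benzoquinone | O=C1C=C(Cl)C(=O)C=C1Cl | starting material
12 | 2,5-dichloro-3-[2-(2-methylbut-3-en-2-yl)-1H-indol-3-yl]benzene-1,4-diol (hydroquinone adduct, not isolated) | C=CC(C)(C)c1[nH]c2ccccc2c1-c1c(O)c(Cl)cc(O)c1Cl | intermediate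
13 | 2,5-dichloro-3-[2-(2-methylbut-3-en-2-yl)-1H-indol-3-yl]-1,4-benzoquinone | C=CC(C)(C)c1[nH]c2ccccc2c1C1=C(Cl)C(=O)C=C(Cl)C1=O | intermediate
14 | 2,5-dichloro-3-{7-[(2R)-2-hydroxy-3-methylbut-3-en-1-yl]-1H-indol-3-yl}-6-[2-(2-methylbut-3-en-2-yl)-1H-indol-3-yl]benzene-1,4-diol (bis(indolyl)hydroquinone, not isolated) | C=CC(C)(C)c1[nH]c2ccccc2c1-c1c(Cl)c(O)c(-c2c[nH]c3c(C[C@@H](O)C(C)=C)cccc23)c(Cl)c1O | intermediate
15 | 2,5-dichloro-3-{7-[(2R)-2-hydroxy-3-methylbut-3-en-1-yl]-1H-indol-3-yl}-6-[2-(2-methylbut-3-en-2-yl)-1H-indol-3-yl]-1,4-benzoquinone | C=CC(C)(C)c1[nH]c2ccccc2c1C1=C(Cl)C(=O)C(c2c[nH]c3c(C[C@@H](O)C(C)=C)cccc23)=C(Cl)C1=O | intermediate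
16 | 2-chloro-5-methoxy-3-{7-[(2R)-2-hydroxy-3-methylbut-3-en-1-yl]-1H-indol-3-yl}-6-[2-(2-methylbut-3-en-2-yl)-1H-indol-3-yl]-1,4-benzoquinone (not isolated) | C=CC(C)(C)c1[nH]c2ccccc2c1C1=C(OC)C(=O)C(c2c[nH]c3c(C[C@@H](O)C(C)=C)cccc23)=C(Cl)C1=O | intermediate
17 | 5-chloro-2-methoxy-3-{7-[(2R)-2-hydroxy-3-methylbut-3-en-1-yl]-1H-indol-3-yl}-6-[2-(2-methylbut-3-en-2-yl)-1H-indol-3-yl]-1,4-benzoquinone (not isolated) | C=CC(C)(C)c1[nH]c2ccccc2c1C1=C(Cl)C(=O)C(c2c[nH]c3c(C[C@@H](O)C(C)=C)cccc23)=C(OC)C1=O | intermediate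
18 | Asterriquinone I, 2,5-dimethoxy-3-{7-[(2R)-2-hydroxy-3-methylbut-3-en-1-yl]-1H-indol-3-yl}-6-[2-(2-methylbut-3-en-2-yl)-1H-indol-3-yl]-1,4-benzoquinone | C=CC(C)(C)c1[nH]c2ccccc2c1C1=C(OC)C(=O)C(c2c[nH]c3c(C[C@@H](O)C(=C)C)cccc23)=C(OC)C1=O | target

## Step count and risk

Total steps: 6. Longest linear sequence: 4 steps (steps 1, 2, 5, 6 from 2-nitrotoluene; equally steps 3, 4, 5, 6 from o-toluidine).

**Step 1 (the proposed new reaction).** The catalyst may be too weakly basic for useful turnover, methacrolein may undergo conjugate addition or polymerise, and retro-addition could erode the ee. The fallback uses only known chemistry and sets out from 1. Wohl–Ziegler bromination (NBS, cat. dibenzoyl peroxide, PhCF3, reflux) gives 2-nitrobenzyl bromide F1. Suzuki–Miyaura coupling with 2-methylprop-1-enylboronic acid pinacol ester (Pd(PPh3)4, K2CO3, dioxane/H2O, 80 °C) gives 1-(3-methylbut-2-en-1-yl)-2-nitrobenzene F2. Shi epoxidation of the trisubstituted alkene (D-fructose-derived Shi ketone 30 mol%, KHSO5, K2CO3, Bu4NHSO4, MeCN/dimethoxymethane/aq. Na2B4O7 buffer, 0 °C) gives (3R)-2,2-dimethyl-3-(2-nitrobenzyl)oxirane F3; this metal-free dioxirane epoxidation sets the stereocentre. Al(OiPr)3 in toluene at reflux then isomerises the epoxide to the isopropenyl carbinol by cleaving the tertiary C–O bond and removing a methyl proton, with the R C–O carbon untouched. The fallback comes back to the route at 3 and costs three extra steps.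

**Step 2 (Bartoli annulation with a free alkoxide).** Bartoli yields are modest at best, and here the bromomagnesium alkoxide next to an o-nitrobenzylic carbon may fragment by retro-addition or be deprotonated at the benzylic position. The fallback sets out from 3 and masks the hydroxyl. TBSCl and imidazole in DMF give (2R)-2-(tert-butyldimethylsilyloxy)-3-methyl-1-(2-nitrophenyl)but-3-ene F4. Treatment with 4 (3.3 equiv, THF, −45 °C) passes through the silylated nitrosoarene F5 and gives 7-[(2R)-2-(tert-butyldimethylsilyloxy)-3-methylbut-3-en-1-yl]-1H-indole F6. TBAF in THF removes the silyl group, and the fallback comes back to the route at 6.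

**Step 5 (second indole addition to the deactivated, hindered quinone 13).** In acetic acid the addition may be too slow, and stronger acid endangers the free allylic alcohol (ionisation or acid-induced isomerisation to the isopropyl ketone). The fallback sets out from 6. TBDPSCl and imidazole in DMF give 7-[(2R)-2-(tert-butyldiphenylsilyloxy)-3-methylbut-3-en-1-yl]-1H-indole F7. With the hydroxyl capped, the addition to 13 can be run under mineral-acid promotion (cat. H2SO4, THF, 0 °C → rt) to the silylated bis(indolyl)hydroquinone F8. DDQ oxidises this to the silylated bis(indolyl)dichloroquinone F9. HF·pyridine in THF cleaves the silyl ether, and the fallback comes back to the route at 15.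

## Further compounds

F1 | step 1 | 2-nitrobenzyl bromide | O=[N+]([O-])c1ccccc1CBr
F2 | step 1 | 1-(3-methylbut-2-en-1-yl)-2-nitrobenzene | CC(C)=CCc1ccccc1[N+](=O)[O-]
F3 | step 1 | (3R)-2,2-dimethyl-3-(2-nitrobenzyl)oxirane | O=[N+]([O-])c1ccccc1C[C@H]1OC1(C)C
F4 | step 2 | (2R)-2-(tert-butyldimethylsilyloxy)-3-methyl-1-(2-nitrophenyl)but-3-ene | O=[N+]([O-])c1ccccc1C[C@@H](O[Si](C)(C)C(C)(C)C)C(C)=C
F5 | step 2 | (2R)-2-(tert-butyldimethylsilyloxy)-3-methyl-1-(2-nitrosophenyl)but-3-ene (not isolated) | O=Nc1ccccc1C[C@@H](O[Si](C)(C)C(C)(C)C)C(C)=C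
F6 | step 2 | 7-[(2R)-2-(tert-butyldimethylsilyloxy)-3-methylbut-3-en-1-yl]-1H-indole | c1cc2cccc(C[C@@H](O[Si](C)(C)C(C)(C)C)C(C)=C)c2[nH]1
F7 | step 5 | 7-[(2R)-2-(tert-butyldiphenylsilyloxy)-3-methylbut-3-en-1-yl]-1H-indole | c1cc2cccc(C[C@@H](O[Si](c3ccccc3)(c3ccccc3)C(C)(C)C)C(C)=C)c2[nH]1
F8 | step 5 | 2,5-dichloro-3-{7-[(2R)-2-(tert-butyldiphenylsilyloxy)-3-methylbut-3-en-1-yl]-1H-indol-3-yl}-6-[2-(2-methylbut-3-en-2-yl)-1H-indol-3-yl]benzene-1,4-diol (not isolated) | C=CC(C)(C)c1[nH]c2ccccc2c1-c1c(Cl)c(O)c(-c2c[nH]c3c(C[C@@H](O[Si](c4ccccc4)(c4ccccc4)C(C)(C)C)C(C)=C)cccc23)c(Cl)c1O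
F9 | step 5 | 2,5-dichloro-3-{7-[(2R)-2-(tert-butyldiphenylsilyloxy)-3-methylbut-3-en-1-yl]-1H-indol-3-yl}-6-[2-(2-methylbut-3-en-2-yl)-1H-indol-3-yl]-1,4-benzoquinone | C=CC(C)(C)c1[nH]c2ccccc2c1C1=C(Cl)C(=O)C(c2c[nH]c3c(C[C@@H](O[Si](c4ccccc4)(c4ccccc4)C(C)(C)C)C(C)=C)cccc23)=C(Cl)C1=O
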